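## Retrosynthetic overview

- The target comes from its 1,19-diacetate by acetate removal. The diacetate comes from the key C–O step: a tartrate-controlled Sharpless epoxidation of the 6,7-olefin of a free 8,12-diol. The oxirane is the only ring and is closed in the last-but-one step.
- C13–C16 come from allylboration of a C12 enal (sets C12) followed by isopropylidene cross-metathesis.
- C9–C12 come from allylboration of a C8 enal (sets C8) followed by cross-metathesis with methacrolein (sets 10E).
- The C1–C8/C19 enal comes from cross-metathesis of neryl acetate (C1–C6, brings the 2Z olefin) with 2-(acetoxymethyl)acrolein (C7, C8, C19).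

Assumption: atom labels are those of the hexadecane chain of the target, with C19 the hydroxymethyl carbon on C7; the facial sense of both allylborations and of the epoxidation is taken from the established empirical models.

## Route

Step 1
Reactants: 1 2-methylidenepropane-1,3-diol
Product: 3 2-(hydroxymethyl)prop-2-en-1-yl acetate, via cyclic orthoester 2 (not isolated)
Conditions: MeC(OMe)3 (1.2 equiv), camphorsulfonic acid (2 mol%), CH2Cl2, rt; then H2O, rt
Reagents that add atoms: trimethyl orthoacetate CC(OC)(OC)OC; water O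
Why: Acid-catalysed orthoester exchange closes the six-membered cyclic orthoester, and its hydrolysis can only open to the monoacetate (orthoester monoacylation of a symmetric 1,3-diol), so no diacetate forms.

Step 2
Reactants: 3 2-(hydroxymethyl)prop-2-en-1-yl acetate
Product: 4 2-formylprop-2-en-1-yl acetate [2-(acetoxymethyl)acrolein]
Conditions: MnO2 (15 equiv), CH2Cl2, rt; filtered and used at once as a cold solution (BHT)
Reagents that add atoms: none
Why: Manganese dioxide oxidises only the allylic primary alcohol to the enal and leaves the acetate alone (allylic alcohol oxidation).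

Step 3
Reactants: 4 2-formylprop-2-en-1-yl acetate (3 equiv); 5 neryl acetate
Product: 6 (2E,6Z)-8-acetoxy-2-(acetoxymethyl)-6-methylocta-2,6-dienal
Conditions: second-generation Hoveyda–Grubbs catalyst RuCl2(H2IMes)(=CH-C6H4-2-OiPr) (5 mol%), toluene, 60 °C, slow argon sparge
Reagents that add atoms: none
Why: Proposed new method: cross-metathesis between a trisubstituted prenyl-type olefin and a 2-(acyloxymethyl)acrolein has not been shown; the ruthenium alkylidene generated from the electron-rich 6,7-olefin of 5 (the 2,3-olefin is hindered and deactivated by the allylic acetate) should add to the 1,1-disubstituted enal with ruthenium on the CH2 carbon, release 2-methylpropene and give the conjugated trisubstituted enal as the E isomer (formyl trans to the chain, as with methacrolein), which fixes C5 cis to the acetoxymethyl carbon; the closest known reaction type is the olefin cross-metathesis of methacrolein with terminal olefins and with prenyl-terminated terpenoids.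

Step 4
Reactants: 6 (2E,6Z)-8-acetoxy-2-(acetoxymethyl)-6-methylocta-2,6-dienal
Product: 8 (2Z,6E,8S)-7-(acetoxymethyl)-8-hydroxy-3-methylundeca-2,6,10-trien-1-yl acetate, via borinate ester 7 (not isolated)
Conditions: (−)-Ipc2B(allyl) (from (+)-α-pinene, 1.3 equiv, commercial solution), Et2O, −78 °C; then pH 7 buffer, MeOH, 30% H2O2, 0 °C
Reagents that add atoms: (−)-B-allyldiisopinocampheylborane C=CCB([C@@H]1C[C@@H]2C[C@H]([C@H]1C)C2(C)C)[C@@H]1C[C@@H]2C[C@H]([C@H]1C)C2(C)C
Why: Brown asymmetric allylboration, in which the (+)-α-pinene-derived allylborane adds through a closed chair transition state to the Si face of the conjugated aldehyde and so sets C8 as S, while the buffered peroxide work-up spares both acetates.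

Step 5
Reactants: 8 (2Z,6E,8S)-7-(acetoxymethyl)-8-hydroxy-3-methylundeca-2,6,10-trien-1-yl acetate; 9 methacrolein (8 equiv)
Product: 10 (2Z,6E,8S,10E)-7-(acetoxymethyl)-8-hydroxy-3,11-dimethyl-12-oxododeca-2,6,10-trien-1-yl acetate
Conditions: second-generation Hoveyda–Grubbs catalyst RuCl2(H2IMes)(=CH-C6H4-2-OiPr) (5 mol%), CH2Cl2, 40 °C
Reagents that add atoms: none
Why: Olefin cross-metathesis of a terminal olefin with methacrolein is a well-precedented pairing that gives the E enal under thermodynamic control, while the hindered trisubstituted olefins and the free alcohol are untouched.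

Step 6
Reactants: 10 (2Z,6E,8S,10E)-7-(acetoxymethyl)-8-hydroxy-3,11-dimethyl-12-oxododeca-2,6,10-trien-1-yl acetate
Product: 12 (2Z,6E,8S,10E,12R)-7-(acetoxymethyl)-8,12-dihydroxy-3,11-dimethylpentadeca-2,6,10,14-tetraen-1-yl acetate, via borinate ester 11 (not isolated)
Conditions: (+)-Ipc2B(allyl) (from (−)-α-pinene, 2.5 equiv, commercial solution), Et2O, −78 °C; then pH 7 buffer, MeOH, 30% H2O2, 0 °C
Reagents that add atoms: (+)-B-allyldiisopinocampheylborane C=CCB([C@H]1C[C@H]2C[C@@H]([C@@H]1C)C2(C)C)[C@H]1C[C@H]2C[C@@H]([C@@H]1C)C2(C)C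
Why: Brown allylboration with the antipodal reagent adds to the Re face of the enal and sets C12 as R under reagent control, the remote C8 centre having no say and the excess reagent covering the free hydroxyl.

Step 7
Reactants: 12 (2Z,6E,8S,10E,12R)-7-(acetoxymethyl)-8,12-dihydroxy-3,11-dimethylpentadeca-2,6,10,14-tetraen-1-yl acetate
Product: 13 (2Z,6E,8S,10E,12R)-7-(acetoxymethyl)-8,12-dihydroxy-3,11,15-trimethylhexadeca-2,6,10,14-tetraen-1-yl acetate
Conditions: 2-methylbut-2-ene (co-solvent), second-generation Grubbs catalyst RuCl2(H2IMes)(PCy3)(=CHPh) (5 mol%), CH2Cl2, 35 °C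
Reagents that add atoms: 2-methylbut-2-ene CC=C(C)C
Why: Cross-metathesis with 2-methylbut-2-ene turns only the monosubstituted olefin into the prenyl terminus (isopropylidene transfer), the trisubstituted olefins being inert.

Step 8
Reactants: 13 (2Z,6E,8S,10E,12R)-7-(acetoxymethyl)-8,12-dihydroxy-3,11,15-trimethylhexadeca-2,6,10,14-tetraen-1-yl acetate
Product: 14 (2Z,6S,7S,8S,10E,12R)-7-(acetoxymethyl)-6,7-epoxy-8,12-dihydroxy-3,11,15-trimethylhexadeca-2,10,14-trien-1-yl acetate
Conditions: Ti(OiPr)4 (20 mol%), L-(+)-diisopropyl tartrate (28 mol%), t-BuOOH (1.5 equiv, decane), 4 Å sieves, CH2Cl2, −20 °C; stopped when 13 is consumed; Na2SO4/water work-up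
Reagents that add atoms: tert-butyl hydroperoxide CC(C)(C)OO
Why: Katsuki–Sharpless epoxidation in its kinetic-resolution sense, where with L-(+)-tartrate the (8S)-allylic alcohol is the fast (matched) partner and takes oxygen on the face that gives the erythro (6S,7S) oxirane, the (12R)-allylic alcohol is the slow (mismatched) partner so the 10,11-olefin is spared, and the acetates switch off the two primary allylic alcohols as directing groups.

Step 9
Reactants: 14 (2Z,6S,7S,8S,10E,12R)-7-(acetoxymethyl)-6,7-epoxy-8,12-dihydroxy-3,11,15-trimethylhexadeca-2,10,14-trien-1-yl acetate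
Product: 15 (2Z,6S,7S,8S,10E,12R)-6,7-epoxy-7-(hydroxymethyl)-3,11,15-trimethylhexadeca-2,10,14-triene-1,8,12-triol
Conditions: K2CO3 (0.2 equiv), MeOH, 0 °C
Reagents that add atoms: none
Why: Zemplén-type transesterification removes both primary acetates, and the oxirane is safe because a Payne shift would need attack at the fully substituted C7.

## Compound list

1 | 2-methylidenepropane-1,3-diol | C=C(CO)CO | starting material
2 | 2-methoxy-2-methyl-5-methylidene-1,3-dioxane (cyclic orthoester) | COC1(C)OCC(=C)CO1 | intermediate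
3 | 2-(hydroxymethyl)prop-2-en-1-yl acetate | CC(=O)OCC(=C)CO | intermediate
4 | 2-formylprop-2-en-1-yl acetate [2-(acetoxymethyl)acrolein] | CC(=O)OCC(=C)C=O | intermediate
5 | neryl acetate, (2Z)-3,7-dimethylocta-2,6-dien-1-yl acetate | CC(C)=CCC/C(C)=C\COC(C)=O | starting material
6 | (2E,6Z)-8-acetoxy-2-(acetoxymethyl)-6-methylocta-2,6-dienal | O=C/C(COC(C)=O)=C/CC/C(C)=C\COC(C)=O | intermediate
7 | borinate ester of 8: C8–O–B(Ipc)2, isopinocampheyl groups from (+)-α-pinene | C=CC[C@H](OB([C@@H]1C[C@@H]2C[C@H]([C@H]1C)C2(C)C)[C@@H]1C[C@@H]2C[C@H]([C@H]1C)C2(C)C)/C(COC(C)=O)=C/CC/C(C)=C\COC(C)=O | intermediate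
8 | (2Z,6E,8S)-7-(acetoxymethyl)-8-hydroxy-3-methylundeca-2,6,10-trien-1-yl acetate | C=CC[C@H](O)/C(COC(C)=O)=C/CC/C(C)=C\COC(C)=O | intermediate
9 | methacrolein, 2-methylprop-2-enal | CC(=C)C=O | starting material
10 | (2Z,6E,8S,10E)-7-(acetoxymethyl)-8-hydroxy-3,11-dimethyl-12-oxododeca-2,6,10-trien-1-yl acetate | O=C/C(C)=C/C[C@H](O)/C(COC(C)=O)=C/CC/C(C)=C\COC(C)=O | intermediate
11 | borinate ester of 12: C12–O–B(Ipc)2, isopinocampheyl groups from (−)-α-pinene | C=CC[C@@H](OB([C@H]1C[C@H]2C[C@@H]([C@@H]1C)C2(C)C)[C@H]1C[C@H]2C[C@@H]([C@@H]1C)C2(C)C)/C(C)=C/C[C@H](O)/C(COC(C)=O)=C/CC/C(C)=C\COC(C)=O | intermediate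
12 | (2Z,6E,8S,10E,12R)-7-(acetoxymethyl)-8,12-dihydroxy-3,11-dimethylpentadeca-2,6,10,14-tetraen-1-yl acetate | C=CC[C@@H](O)/C(C)=C/C[C@H](O)/C(COC(C)=O)=C/CC/C(C)=C\COC(C)=O | intermediate
13 | (2Z,6E,8S,10E,12R)-7-(acetoxymethyl)-8,12-dihydroxy-3,11,15-trimethylhexadeca-2,6,10,14-tetraen-1-yl acetate | CC(C)=CC[C@@H](O)/C(C)=C/C[C@H](O)/C(COC(C)=O)=C/CC/C(C)=C\COC(C)=O | intermediate
14 | (2Z,6S,7S,8S,10E,12R)-7-(acetoxymethyl)-6,7-epoxy-8,12-dihydroxy-3,11,15-trimethylhexadeca-2,10,14-trien-1-yl acetate | CC(C)=CC[C@@H](O)/C(C)=C/C[C@H](O)[C@]1(COC(C)=O)O[C@H]1CC/C(C)=C\COC(C)=O | intermediate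
15 | (2Z,6S,7S,8S,10E,12R)-6,7-epoxy-7-(hydroxymethyl)-3,11,15-trimethylhexadeca-2,10,14-triene-1,8,12-triol | CC(C)=CC[C@@H](O)/C(C)=C/C[C@H](O)[C@]1(CO)O[C@H]1CC/C(C)=C\CO | target

## Step count and risks

Total step count: 9. Longest linear sequence: 9 steps (1 to 15 through steps 1–9); neryl acetate 5 enters at step 3 and is 7 steps from the target.

Steps most likely to fail:

**Step 3 (the proposed new cross-metathesis).** Two hindered partners may give low conversion, and 4 is a sensitive electrophile. The fallback uses known chemistry, sets out from 5 and comes back at 6. Ozonolysis of the 6,7-olefin of 5 (O3, CH2Cl2, pyridine, −78 °C) gives (4Z)-6-acetoxy-4-methylhex-4-enal F1. Wittig reaction with (triphenylphosphoranylidene)acetaldehyde gives (2E,6Z)-8-acetoxy-6-methylocta-2,6-dienal F2. α-Iodination (I2, K2CO3, cat. DMAP, THF/H2O) gives (2Z,6Z)-8-acetoxy-2-iodo-6-methylocta-2,6-dienal F3. Stille coupling with (tributylstannyl)methanol [Pd(PPh3)4] gives, with retention of geometry, (2E,6Z)-8-acetoxy-2-(hydroxymethyl)-6-methylocta-2,6-dienal F4. Acetylation (Ac2O, pyridine) gives 6.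

**Step 4 (first allylboration).** The 2-(acetoxymethyl) enal is a sensitive electrophile and the selectivity on this α-branched enal may be modest. The fallback sets C8 by reduction instead of addition; it sets out from 6 and comes back at 8. Indium-mediated Barbier allylation (allyl bromide, In, THF/H2O) gives racemic (2Z,6E)-7-(acetoxymethyl)-8-hydroxy-3-methylundeca-2,6,10-trien-1-yl acetate F5. Buffered Dess–Martin oxidation gives (2Z,6E)-7-(acetoxymethyl)-3-methyl-8-oxoundeca-2,6,10-trien-1-yl acetate F6. Corey–Bakshi–Shibata reduction with (R)-2-methyl-CBS-oxazaborolidine and catecholborane at −78 °C gives the catecholborate ester of 8 F7, which is hydrolysed on work-up to 8.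

**Step 8 (late epoxidation).** The electron-poor 6,7-olefin may react slowly, and leakage at the mismatched 10,11-olefin would cost material. The fallback epoxidises before the second allylic alcohol exists and relies on substrate control; it sets out from 8 and comes back at 14. VO(acac)2-catalysed epoxidation of 8 with t-BuOOH (CH2Cl2, 0 °C; erythro by allylic 1,2-strain, the terminal olefin being only homoallylic) gives (2Z,6S,7S,8S)-7-(acetoxymethyl)-6,7-epoxy-8-hydroxy-3-methylundeca-2,10-dien-1-yl acetate F8. Cross-metathesis with 9 gives (2Z,6S,7S,8S,10E)-7-(acetoxymethyl)-6,7-epoxy-8-hydroxy-3,11-dimethyl-12-oxododeca-2,10-dien-1-yl acetate F9. Allylboration with (+)-Ipc2B(allyl) gives the C12 diisopinocampheylborinate F10, and buffered peroxide work-up gives (2Z,6S,7S,8S,10E,12R)-7-(acetoxymethyl)-6,7-epoxy-8,12-dihydroxy-3,11-dimethylpentadeca-2,10,14-trien-1-yl acetate F11. Cross-metathesis with 2-methylbut-2-ene gives 14.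

## Further compounds

F1 | step 3 | (4Z)-6-acetoxy-4-methylhex-4-enal | O=CCC/C(C)=C\COC(C)=O
F2 | step 3 | (2E,6Z)-8-acetoxy-6-methylocta-2,6-dienal | O=C/C=C/CC/C(C)=C\COC(C)=O
F3 | step 3 | (2Z,6Z)-8-acetoxy-2-iodo-6-methylocta-2,6-dienal | O=C/C(I)=C/CC/C(C)=C\COC(C)=O
F4 | step 3 | (2E,6Z)-8-acetoxy-2-(hydroxymethyl)-6-methylocta-2,6-dienal | O=C/C(CO)=C/CC/C(C)=C\COC(C)=O
F5 | step 4 | racemic (2Z,6E)-7-(acetoxymethyl)-8-hydroxy-3-methylundeca-2,6,10-trien-1-yl acetate | C=CCC(O)/C(COC(C)=O)=C/CC/C(C)=C\COC(C)=O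
F6 | step 4 | (2Z,6E)-7-(acetoxymethyl)-3-methyl-8-oxoundeca-2,6,10-trien-1-yl acetate | C=CCC(=O)/C(COC(C)=O)=C/CC/C(C)=C\COC(C)=O
F7 | step 4 | catecholborate ester of 8 | C=CC[C@H](OB1Oc2ccccc2O1)/C(COC(C)=O)=C/CC/C(C)=C\COC(C)=O
F8 | step 8 | (2Z,6S,7S,8S)-7-(acetoxymethyl)-6,7-epoxy-8-hydroxy-3-methylundeca-2,10-dien-1-yl acetate | C=CC[C@H](O)[C@]1(COC(C)=O)O[C@H]1CC/C(C)=C\COC(C)=O
F9 | step 8 | (2Z,6S,7S,8S,10E)-7-(acetoxymethyl)-6,7-epoxy-8-hydroxy-3,11-dimethyl-12-oxododeca-2,10-dien-1-yl acetate | O=C/C(C)=C/C[C@H](O)[C@]1(COC(C)=O)O[C@H]1CC/C(C)=C\COC(C)=O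
F10 | step 8 | C12 diisopinocampheylborinate of F11, isopinocampheyl groups from (−)-α-pinene | C=CC[C@@H](OB([C@H]1C[C@H]2C[C@@H]([C@@H]1C)C2(C)C)[C@H]1C[C@H]2C[C@@H]([C@@H]1C)C2(C)C)/C(C)=C/C[C@H](O)[C@]1(COC(C)=O)O[C@H]1CC/C(C)=C\COC(C)=O
F11 | step 8 | (2Z,6S,7S,8S,10E,12R)-7-(acetoxymethyl)-6,7-epoxy-8,12-dihydroxy-3,11-dimethylpentadeca-2,10,14-trien-1-yl acetate | C=CC[C@@H](O)/C(C)=C/C[C@H](O)[C@]1(COC(C)=O)O[C@H]1CC/C(C)=C\COC(C)=O
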